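**Plan**

- Target: (R)-4-bromo-5-(dibromomethylidene)-3-(1-hydroxybutyl)furan-2(5H)-one. Ring atoms are O1, C2 (lactone C=O), C3, C4 (Br) and C5 (=CBr2); the carbinol carbon is C1', read from the SMILES as R.
- Enabling feature: C4 is the β-carbon of the lactone enone and carries Br, so it is a vinylogous acyl bromide and the ring is a masked 5-ylidene tetronic acid. O1–C5(=CBr2)–C4 is an enolised dibromopyruvate and C2–C3–C1' is a 3-hydroxyhexanoyl unit.
- Retrosynthetic cuts, in order: C4–Br back to C4–OH; the C3–C4 bond (Claisen bond between the acyl α-carbon and an ester carbon); the O1–C2 ester bond. This leaves (R)-3-silyloxyhexanoic acid and methyl 3,3-dibromopyruvate.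
- Forward: the C6 acid (steps 1–3) and the C3 keto ester (step 4) are joined as an enol ester (step 5). The only ring is closed between C3 and C4 by a Dieckmann condensation that mirrors tetronate biogenesis (β-oxygenated acyl chain plus a three-carbon α-oxo acid unit). It delivers the ring, the C4 oxidation level and the CBr2 group at once; OH to Br and desilylation finish the route.
- Stereochemistry: C1' comes from Noyori hydrogenation of methyl 3-oxohexanoate with the (R)-BINAP ruthenium catalyst. It is carried as a TBS ether, which also blocks retro-aldol cleavage and dehydration at the tetronic acid stage.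

Key step: step 6

Remark: methyl 3-oxohexanoate and methyl pyruvate are taken as the commercial starting materials; keto ester 6 is used freshly distilled and anhydrous because it hydrates readily.

**Route**

Step 1
Reactants: 1 methyl 3-oxohexanoate
Product: 2 methyl (3R)-3-hydroxyhexanoate
Conditions: H2 (50 atm), RuCl2[(R)-BINAP] (0.1 mol %), MeOH, 50 °C
Reagents that add atoms: none
Why: Noyori asymmetric hydrogenation of a β-keto ester, in which the substrate chelates the (R)-BINAP–ruthenium hydride through both carbonyl groups and hydride is delivered to the face that gives the (R)-carbinol (the same sense as for methyl acetoacetate), setting the only stereocentre of the target.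

Step 2
Reactants: 2 methyl (3R)-3-hydroxyhexanoate
Product: 3 methyl (3R)-3-[(tert-butyldimethylsilyl)oxy]hexanoate
Conditions: TBSCl, imidazole, DMF, rt
Reagents that add atoms: tert-butyldimethylsilyl chloride, CC(C)(C)[Si](C)(C)Cl
Why: Standard imidazole-promoted silylation of a secondary alcohol, needed because a free 1-hydroxyalkyl group on a tetronic acid would be an aldol adduct open to retro-aldol cleavage and dehydration.

Step 3
Reactants: 3 methyl (3R)-3-[(tert-butyldimethylsilyl)oxy]hexanoate
Product: 4 (3R)-3-[(tert-butyldimethylsilyl)oxy]hexanoic acid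
Conditions: LiOH, THF/MeOH/H2O, 0 °C to rt; then cold 1 M HCl to pH 3–4
Reagents that add atoms: lithium hydroxide, [Li+].[OH-]
Why: Saponification of a methyl ester, in which hydroxide adds to the ester carbonyl faster than it enolises the ester toward β-elimination, so the secondary silyl ether and the non-acidic β-stereocentre should survive.

Step 4
Reactants: 5 methyl pyruvate
Product: 6 methyl 3,3-dibromo-2-oxopropanoate
Conditions: Br2 (2.05 equiv), H2SO4 (cat.), CH2Cl2, reflux; distillation
Reagents that add atoms: bromine, BrBr
Why: Acid-catalysed α-bromination of a ketone through its enol; the α-keto ester has a single enolisable carbon, so both bromine atoms enter at C3, and each bromine slows the next enolisation so that the reaction can be held at the dibromide by stoichiometry.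

Step 5
Reactants: 4 (3R)-3-[(tert-butyldimethylsilyl)oxy]hexanoic acid; 6 methyl 3,3-dibromo-2-oxopropanoate
Product: 8 methyl 3,3-dibromo-2-{[(3R)-3-[(tert-butyldimethylsilyl)oxy]hexanoyl]oxy}prop-2-enoate, via acyl chloride 7 (not isolated)
Conditions: (COCl)2, DMF (cat.), CH2Cl2, 0 °C to rt, evaporation; then 6, iPr2NEt (slow addition), CH2Cl2, −30 °C to 0 °C
Reagents that add atoms: oxalyl chloride, ClC(=O)C(=O)Cl (source of the chlorine in 7; none of its atoms remain in 8)
Why: Acyl chloride formation under Vilsmeier catalysis followed by O-acylation of the amine-generated enolate of the α-keto ester, the known way to 2-acyloxyacrylates from pyruvates; attack through oxygen is enforced because the carbon terminus is a fully substituted CBr2 centre and the acyl chloride is a hard electrophile.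

Step 6
Reactants: 8 methyl 3,3-dibromo-2-{[(3R)-3-[(tert-butyldimethylsilyl)oxy]hexanoyl]oxy}prop-2-enoate
Product: 10 3-[(1R)-1-[(tert-butyldimethylsilyl)oxy]butyl]-5-(dibromomethylidene)-4-hydroxyfuran-2(5H)-one, via lithium tetronate 9 (not isolated)
Conditions: LiN(SiMe3)2 (2.1 equiv), THF, −78 °C (slow addition of 8) to −20 °C; then cold 1 M HCl
Reagents that add atoms: lithium hexamethyldisilazide, [Li+].C[Si](C)(C)[N-][Si](C)(C)C (source of the lithium in 9; none of its atoms remain in 10)
Why: Deprotonation at C3, the only acidic C–H of 8, gives the lithium ester enolate, which attacks the methyl ester carbonyl (the future C4) across the enol oxygen; loss of methoxide and deprotonation of the resulting 2,4-dione drive the equilibrium to the tetronate 9 (Dieckmann condensation in the Lacey tetronic acid mode, the laboratory counterpart of the union of a β-oxygenated acyl chain and a three-carbon α-oxo acid unit by which tetronate rings arise in nature). The closest known reaction type is the Dieckmann closure of 2-acyloxyacrylates (enol esters of α-keto esters) to 5-ylidene tetronic acids, as used for pulvinone-type 5-arylidene tetronic acids. The furanone ring closes in the 5-exo-trig mode at the ester carbonyl, and the bromine cis to the ester twists that ester out of conjugation with C5=CBr2, which raises its electrophilicity and lines its π* orbital up with the in-plane approach of C3. No stereocentre is created; C1' is not acidic and cannot be scrambled by retro-aldol cleavage because its oxygen is silylated. The step needs C-acylation at the ester to outrun fragmentation of the enolate to a ketene and the dibromo-enolate, β-elimination of silanolate and conjugate attack on CBr2 (5-endo-trig, disfavoured); low temperature, a hindered non-nucleophilic amide base and the five-ring geometry should secure this, and formation of the tetronate salt removes the product from all equilibria.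

Step 7
Reactants: 10 3-[(1R)-1-[(tert-butyldimethylsilyl)oxy]butyl]-5-(dibromomethylidene)-4-hydroxyfuran-2(5H)-one
Product: 11 4-bromo-3-[(1R)-1-[(tert-butyldimethylsilyl)oxy]butyl]-5-(dibromomethylidene)furan-2(5H)-one
Conditions: (COBr)2, DMF (1.2 equiv), CH2Cl2, 0 °C (preformed bromoiminium salt); then 10, 2,6-lutidine (1.1 equiv), 0 °C to rt
Reagents that add atoms: oxalyl bromide, BrC(=O)C(=O)Br
Why: Vilsmeier-type deoxybromination of a tetronic acid, in which the bromoiminium salt activates the vinylogous-acid oxygen at C4 and bromide then displaces the formamide leaving group by addition–elimination at the enone β-carbon (the standard conversion of tetronic acids into 4-bromo-2(5H)-furanones), while the lutidine takes up HBr so that the silyl ether survives.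

Step 8
Reactants: 11 4-bromo-3-[(1R)-1-[(tert-butyldimethylsilyl)oxy]butyl]-5-(dibromomethylidene)furan-2(5H)-one
Product: 12 (R)-4-bromo-5-(dibromomethylidene)-3-(1-hydroxybutyl)furan-2(5H)-one (CNP0138117.1)
Conditions: aq. HF (48 %), MeCN, 0 °C to rt
Reagents that add atoms: none
Why: Acidic fluoride cleavage of a secondary TBS ether, chosen because the bromofuranone core is stable to acid whereas basic fluoride sources would attack the C4–Br vinylogous acyl bromide and the enol lactone; C1' cannot ionise next to the electron-poor C3, so its configuration should be retained.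

**Compound list**

1 | methyl 3-oxohexanoate | CCCC(=O)CC(=O)OC | starting material
2 | methyl (3R)-3-hydroxyhexanoate | CCC[C@@H](O)CC(=O)OC | intermediate
3 | methyl (3R)-3-[(tert-butyldimethylsilyl)oxy]hexanoate | CCC[C@@H](O[Si](C)(C)C(C)(C)C)CC(=O)OC | intermediate
4 | (3R)-3-[(tert-butyldimethylsilyl)oxy]hexanoic acid | CCC[C@@H](O[Si](C)(C)C(C)(C)C)CC(=O)O | intermediate
5 | methyl pyruvate | CC(=O)C(=O)OC | starting material
6 | methyl 3,3-dibromo-2-oxopropanoate | COC(=O)C(=O)C(Br)Br | intermediate
7 | (3R)-3-[(tert-butyldimethylsilyl)oxy]hexanoyl chloride (formed in the flask in step 5) | CCC[C@@H](O[Si](C)(C)C(C)(C)C)CC(=O)Cl | intermediate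
8 | methyl 3,3-dibromo-2-{[(3R)-3-[(tert-butyldimethylsilyl)oxy]hexanoyl]oxy}prop-2-enoate | CCC[C@@H](O[Si](C)(C)C(C)(C)C)CC(=O)OC(=C(Br)Br)C(=O)OC | intermediate
9 | lithium 3-[(1R)-1-[(tert-butyldimethylsilyl)oxy]butyl]-5-(dibromomethylidene)-2-oxo-2,5-dihydrofuran-4-olate (formed in the flask in step 6) | CCC[C@@H](O[Si](C)(C)C(C)(C)C)C1=C([O-])C(=C(Br)Br)OC1=O.[Li+] | intermediate
10 | 3-[(1R)-1-[(tert-butyldimethylsilyl)oxy]butyl]-5-(dibromomethylidene)-4-hydroxyfuran-2(5H)-one | CCC[C@@H](O[Si](C)(C)C(C)(C)C)C1=C(O)C(=C(Br)Br)OC1=O | intermediate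
11 | 4-bromo-3-[(1R)-1-[(tert-butyldimethylsilyl)oxy]butyl]-5-(dibromomethylidene)furan-2(5H)-one | CCC[C@@H](O[Si](C)(C)C(C)(C)C)C1=C(Br)C(=C(Br)Br)OC1=O | intermediate
12 | (R)-4-bromo-5-(dibromomethylidene)-3-(1-hydroxybutyl)furan-2(5H)-one | CCC[C@@H](O)C1=C(Br)C(=C(Br)Br)OC1=O | target

**Step count**

Total steps: 8. Longest linear sequence: 7 steps (steps 1, 2, 3, 5, 6, 7, 8); step 4 is a one-step side branch.

**Steps most likely to fail**

1. Step 6 (Dieckmann closure). What may go wrong: fragmentation of the ester enolate into a ketene by expulsion of the well-stabilised dibromo-enolate, or attack on the hindered ester that is too slow to compete with that loss. Fallback: the bromine atoms of the exocyclic carbon are introduced after ring closure, so that the enolate faces a poorer leaving group and an unhindered ester. It sets out from acid 4 and returns at 11. The acyl chloride 7 is made as in step 5 and used to O-acylate methyl pyruvate 5 (Et3N, DMAP cat., CH2Cl2), giving methyl 2-{[(3R)-3-[(tert-butyldimethylsilyl)oxy]hexanoyl]oxy}prop-2-enoate F1. Dieckmann closure (LiN(SiMe3)2, THF, −78 °C) should give 3-[(1R)-1-[(tert-butyldimethylsilyl)oxy]butyl]-4-hydroxy-5-methylidenefuran-2(5H)-one F2. Bromination at C4 as in step 7 should give 4-bromo-3-[(1R)-1-[(tert-butyldimethylsilyl)oxy]butyl]-5-methylidenefuran-2(5H)-one F3. Addition of Br2 (CH2Cl2, 0 °C) to the exocyclic enol double bond should give 4,5-dibromo-5-(bromomethyl)-3-[(1R)-1-[(tert-butyldimethylsilyl)oxy]butyl]furan-2(5H)-one F4 (C5 epimers), and Et3N should remove HBr to give (5Z)-4-bromo-5-(bromomethylidene)-3-[(1R)-1-[(tert-butyldimethylsilyl)oxy]butyl]furan-2(5H)-one F5. A second addition of Br2 should give 4,5-dibromo-5-(dibromomethyl)-3-[(1R)-1-[(tert-butyldimethylsilyl)oxy]butyl]furan-2(5H)-one F6, and a second dehydrobromination with Et3N returns to the route at 11.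

2. Step 5 (enol ester formation). What may go wrong: base-induced self-condensation or loss of bromine from the very electrophilic keto ester 6 faster than O-acylation of its enolate. Fallback: the enol ester double bond is made by elimination after a conventional esterification of a saturated alcohol. It sets out from acid 4 (as acyl chloride 7) and returns at 8. The alcohol, methyl 3,3,3-tribromo-2-hydroxypropanoate F7, is obtained by addition of the tribromomethyl anion (bromoform, DBU, THF, −20 °C) to methyl glyoxylate. Esterification with 7 (pyridine, DMAP cat., CH2Cl2) should give methyl 3,3,3-tribromo-2-{[(3R)-3-[(tert-butyldimethylsilyl)oxy]hexanoyl]oxy}propanoate F8 (C2 epimers). Its C2–H is flanked by the ester and acyloxy groups and lies next to the CBr3 group, so Et3N (CH2Cl2, 0 °C) should remove HBr, as in the known conversion of trihalomethyl carbinol derivatives into 1,1-dihaloalkenes, and return to the route at 8.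

3. Step 7 (hydroxyl to bromide). What may go wrong: acid-promoted loss of the silyl ether (ionisation at C1' assisted by the enol) before the enol oxygen is activated, or activation at the lactone carbonyl oxygen instead of the C4 oxygen. Fallback: the hydroxyl is converted into a sulfonate under basic conditions and exchanged for bromide in a separate step. It sets out from 10 and returns at 11. Tf2O and iPr2NEt (CH2Cl2, −78 °C) should give 3-[(1R)-1-[(tert-butyldimethylsilyl)oxy]butyl]-5-(dibromomethylidene)-2-oxo-2,5-dihydrofuran-4-yl trifluoromethanesulfonate F9. LiBr in THF (rt to 50 °C) should then replace triflate by bromide through conjugate addition–elimination at C4, returning to the route at 11.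

**Further compounds**

F1 | step 6 | methyl 2-{[(3R)-3-[(tert-butyldimethylsilyl)oxy]hexanoyl]oxy}prop-2-enoate | CCC[C@@H](O[Si](C)(C)C(C)(C)C)CC(=O)OC(=C)C(=O)OC
F2 | step 6 | 3-[(1R)-1-[(tert-butyldimethylsilyl)oxy]butyl]-4-hydroxy-5-methylidenefuran-2(5H)-one | CCC[C@@H](O[Si](C)(C)C(C)(C)C)C1=C(O)C(=C)OC1=O
F3 | step 6 | 4-bromo-3-[(1R)-1-[(tert-butyldimethylsilyl)oxy]butyl]-5-methylidenefuran-2(5H)-one | CCC[C@@H](O[Si](C)(C)C(C)(C)C)C1=C(Br)C(=C)OC1=O
F4 | step 6 | 4,5-dibromo-5-(bromomethyl)-3-[(1R)-1-[(tert-butyldimethylsilyl)oxy]butyl]furan-2(5H)-one (C5 epimers) | CCC[C@@H](O[Si](C)(C)C(C)(C)C)C1=C(Br)C(Br)(CBr)OC1=O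
F5 | step 6 | (5Z)-4-bromo-5-(bromomethylidene)-3-[(1R)-1-[(tert-butyldimethylsilyl)oxy]butyl]furan-2(5H)-one | CCC[C@@H](O[Si](C)(C)C(C)(C)C)C1=C(Br)/C(=C/Br)OC1=O
F6 | step 6 | 4,5-dibromo-5-(dibromomethyl)-3-[(1R)-1-[(tert-butyldimethylsilyl)oxy]butyl]furan-2(5H)-one (C5 epimers) | CCC[C@@H](O[Si](C)(C)C(C)(C)C)C1=C(Br)C(Br)(C(Br)Br)OC1=O
F7 | step 5 | methyl 3,3,3-tribromo-2-hydroxypropanoate | COC(=O)C(O)C(Br)(Br)Br
F8 | step 5 | methyl 3,3,3-tribromo-2-{[(3R)-3-[(tert-butyldimethylsilyl)oxy]hexanoyl]oxy}propanoate (C2 epimers) | CCC[C@@H](O[Si](C)(C)C(C)(C)C)CC(=O)OC(C(=O)OC)C(Br)(Br)Br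
F9 | step 7 | 3-[(1R)-1-[(tert-butyldimethylsilyl)oxy]butyl]-5-(dibromomethylidene)-2-oxo-2,5-dihydrofuran-4-yl trifluoromethanesulfonate | CCC[C@@H](O[Si](C)(C)C(C)(C)C)C1=C(OS(=O)(=O)C(F)(F)F)C(=C(Br)Br)OC1=O
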